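**Plan**

Numbering follows the carotenoid: C1 is the side-chain carbinol carbon, C2–C6 are the ring, C7–C15 and C15′–C1′ the polyene.
Cuts, last to first: C11=C12 (Wittig; ring C15 phosphonium salt + C25 polyenal), C10–C11 and C7=C8 (vinyl addition, Horner–Wadsworth–Emmons), the ring bond C4–C5 (SmI2 Barbier), C5–C6 (acetylation) and C1–C2 (conjugate addition).
Enabling feature: the ring carbinol carbon C5 (OH, CH3) lies β to C7 through C6, so with C7 as an ester the unit C5–C6–C7 is an acetoacetate, and C4, the end of the two-carbon arm C3–C4 on C2, can add to the C5 ketone and close the five-membered ring.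
Forward: lactone, open-chain chloro ester, acetoacetate, iodide, closure of the only ring, hydration to the C1 carbinol, C7 aldehyde, C13 enone, C15 salt, then union with the C25 aldehyde made from pseudoionone and the C10 dialdehyde.
Stereochemistry: C2 from the Rh/(R)-BINAP conjugate addition; C5 from samarium chelation (OH cis to C7); C6 by dynamic selection in the same closure (C7 trans to the C2 substituent); E-alkenes from HWE, Wittig, crystallisation and final thermal equilibration.

Key step: step 6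

Remark: the (R)-ligand in step 1 is assigned by analogy with aryl and alkenyl transfers to the same lactone; should the sense prove opposite, (S)-BINAP is used and nothing else changes.

**Route**

Step 1
Reactants: 1 5,6-dihydro-2H-pyran-2-one; 2 isopropenylboronic acid pinacol ester
Product: 3 (4R)-4-(prop-1-en-2-yl)oxan-2-one
Conditions: Rh(acac)(C2H4)2 (3 mol %), (R)-BINAP (3.3 mol %), 2 (2.5 equiv), dioxane/H2O 10:1, 100 °C
Reagents that add atoms: none
Why: Hayashi–Miyaura conjugate addition, in which the isopropenyl–rhodium species formed by transmetalation inserts the lactone C=C and water protonates the rhodium enolate, the BINAP-bound monovalent rhodium choosing the enoate face that should give (R)-configured C2.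

Step 2
Reactants: 3 (4R)-4-(prop-1-en-2-yl)oxan-2-one
Product: 4 ethyl (3R)-3-(2-hydroxyethyl)-4-methylpent-4-enoate
Conditions: NaOEt (0.1 equiv), EtOH, 0 °C → rt; AcOH (0.1 equiv); concentrate cold, use crude
Reagents that add atoms: ethanol CCO
Why: Base-catalysed ring-opening transesterification, which in ethanol as solvent should lie on the side of the δ-hydroxy ester; the product is neutralised and used at once so that it does not relactonise, and the stereocentre is untouched.

Step 3
Reactants: 4 ethyl (3R)-3-(2-hydroxyethyl)-4-methylpent-4-enoate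
Product: 5 ethyl (3S)-3-(2-chloroethyl)-4-methylpent-4-enoate (same spatial arrangement; the descriptor changes with the priorities)
Conditions: PPh3, CCl4, CH2Cl2, 40 °C
Reagents that add atoms: tetrachloromethane ClC(Cl)(Cl)Cl
Why: Appel reaction, an SN2 displacement of the alkoxyphosphonium by chloride at the primary carbon under neutral conditions that spares ester and isopropenyl group; a chloride is chosen because it survives the enolate chemistry of step 4.

Step 4
Reactants: 5 ethyl (3S)-3-(2-chloroethyl)-4-methylpent-4-enoate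
Product: 7 ethyl (3R)-2-acetyl-3-(2-chloroethyl)-4-methylpent-4-enoate (both C2 epimers), via lithium ester enolate 6 (not isolated)
Conditions: LiN(SiMe3)2 (2.2 equiv), THF, −78 °C; MeC(O)N(OMe)Me (1.3 equiv), −78 → −10 °C; AcOH
Reagents that add atoms: N-methoxy-N-methylacetamide CC(=O)N(C)OC
Why: Claisen-type C-acylation of a lithium ester enolate by an N-methoxy-N-methylamide, in which the second equivalent of amide base takes up the acidic proton of the β-keto ester and the primary chloride does not alkylate the enolates below 0 °C; C6 (carotenoid numbering) forms as an epimer mixture, which is what step 6 needs.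

Step 5
Reactants: 7 ethyl (3R)-2-acetyl-3-(2-chloroethyl)-4-methylpent-4-enoate
Product: 8 ethyl (3R)-2-acetyl-3-(2-iodoethyl)-4-methylpent-4-enoate (both C2 epimers)
Conditions: NaI (5 equiv), acetone, 56 °C, dark
Reagents that add atoms: sodium iodide [Na+].[I-]
Why: Finkelstein reaction, an SN2 halide exchange driven by precipitation of NaCl under neutral conditions, so that the β-keto ester is not converted to its enolate and cannot O-alkylate to a dihydropyran.

Step 6
Reactants: 8 ethyl (3R)-2-acetyl-3-(2-iodoethyl)-4-methylpent-4-enoate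
Product: 9 ethyl (1S,2R,5R)-2-hydroxy-2-methyl-5-(prop-1-en-2-yl)cyclopentane-1-carboxylate
Conditions: SmI2 (2.2 equiv, 0.1 M in THF, added over 2 h), THF, −78 → −20 °C; pH 7 buffer
Reagents that add atoms: none
Why: Divalent samarium transfers an electron to the C–I bond (or to the samarium-bound ketone), and the resulting C4 radical or alkylsamarium adds to the C5 ketone while trivalent samarium bridges the C5 oxygen and the ester carbonyl in a six-membered chelate; this is a samarium Barbier reaction. The closest known case is the SmI2 cyclisation of 2-(3-iodopropyl) β-keto esters to cis-2-hydroxycyclopentanecarboxylates, of which 8 is the parent acetoacetate with one extra branch. The cyclopentane closes 5-exo-trig onto the carbonyl through the new C4–C5 bond. C5 is set by the chelate, which holds the C5–O bond syn to the ester so that the hydroxyl ends up cis to C7. C6 is not fixed in 8: its epimers exchange through the enol or samarium enolate (the first alkoxide formed acts as base), and closure should run through the transition state with the isopropenyl group pseudoequatorial and trans to the ester, so the C2 centre from step 1 decides both new centres. The step needs epimerisation to outpace closure and addition to outpace plain C–I reduction; slow addition of the reductant keeps the cyclisation reagent-limited, and the isopropenyl group is inert to SmI2.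

Step 7
Reactants: 9 ethyl (1S,2R,5R)-2-hydroxy-2-methyl-5-(prop-1-en-2-yl)cyclopentane-1-carboxylate
Product: 10 ethyl (1S,2R,5R)-2-hydroxy-5-(2-hydroxypropan-2-yl)-2-methylcyclopentane-1-carboxylate
Conditions: Mn(dpm)3 (5 mol %; dpm = 2,2,6,6-tetramethylheptane-3,5-dionate), PhSiH3 (2 equiv), O2 (1 atm), i-PrOH, 0 °C → rt
Reagents that add atoms: dioxygen O=O
Why: Mukaiyama hydration, in which hydrogen-atom transfer from a manganese hydride to the 1,1-disubstituted alkene gives the tertiary radical that is trapped by O2 and reduced to the Markovnikov alcohol; no stereocentre forms, and the trans relation of C1 and C7 on the ring keeps the new hydroxyl from lactonising onto the ester.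

Step 8
Reactants: 10 ethyl (1S,2R,5R)-2-hydroxy-5-(2-hydroxypropan-2-yl)-2-methylcyclopentane-1-carboxylate
Product: 11 (1R,2R,3R)-2-(hydroxymethyl)-3-(2-hydroxypropan-2-yl)-1-methylcyclopentan-1-ol
Conditions: LiAlH4 (3 equiv), THF, 0 °C → rt; H2O, aq. NaOH work-up
Reagents that add atoms: none
Why: Hydride reduction of the ester to the primary alcohol with the two tertiary alkoxides as spectators; β-hydroxy esters are reduced to 1,3-diols faster than the aluminium aldolate fragments at this temperature.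

Step 9
Reactants: 11 (1R,2R,3R)-2-(hydroxymethyl)-3-(2-hydroxypropan-2-yl)-1-methylcyclopentan-1-ol
Product: 12 (1S,2R,5R)-2-hydroxy-5-(2-hydroxypropan-2-yl)-2-methylcyclopentane-1-carbaldehyde
Conditions: TEMPO (10 mol %), PhI(OAc)2 (1.1 equiv), CH2Cl2, 0 °C → rt; used at once
Reagents that add atoms: none
Why: Oxoammonium oxidation takes only the primary alcohol, stops at the aldehyde and needs no base, which limits retro-aldol cleavage and leaves C6 in its more stable configuration; a lactol with the C1 hydroxyl is disfavoured because it would be a trans-fused bicyclo[3.3.0] system.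

Step 10
Reactants: 12 (1S,2R,5R)-2-hydroxy-5-(2-hydroxypropan-2-yl)-2-methylcyclopentane-1-carbaldehyde
Product: 13 (3E)-4-[(1S,2R,5R)-2-hydroxy-5-(2-hydroxypropan-2-yl)-2-methylcyclopentyl]but-3-en-2-one
Conditions: (MeO)2P(O)CH2C(O)CH3 (1.5 equiv), LiCl, i-Pr2NEt, MeCN, rt
Reagents that add atoms: dimethyl (2-oxopropyl)phosphonate COP(=O)(OC)CC(C)=O
Why: Horner–Wadsworth–Emmons olefination under LiCl/tertiary-amine conditions, where the lithium-chelated phosphonate is deprotonated without forming an alkoxide from the β-hydroxy aldehyde and the stabilised anion should give the (E)-enone.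

Step 11
Reactants: 13 (3E)-4-[(1S,2R,5R)-2-hydroxy-5-(2-hydroxypropan-2-yl)-2-methylcyclopentyl]but-3-en-2-one
Product: 14 (1R,2S,3R)-2-[(1E)-3-hydroxy-3-methylpenta-1,4-dien-1-yl]-3-(2-hydroxypropan-2-yl)-1-methylcyclopentan-1-ol (both epimers at the new carbinol carbon)
Conditions: CH2=CHMgBr (4 equiv), THF, −78 → 0 °C; H2O
Reagents that add atoms: vinylmagnesium bromide C=C[Mg]Br
Why: Grignard 1,2-addition to the enone carbonyl as in the vinylation of ionones, two equivalents being spent on the hydroxyl groups; the new carbinol centre is lost again in step 12.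

Step 12
Reactants: 14 (1R,2S,3R)-2-[(1E)-3-hydroxy-3-methylpenta-1,4-dien-1-yl]-3-(2-hydroxypropan-2-yl)-1-methylcyclopentan-1-ol
Product: 15 [(2E,4E)-5-[(1S,2R,5R)-2-hydroxy-5-(2-hydroxypropan-2-yl)-2-methylcyclopentyl]-3-methylpenta-2,4-dien-1-yl]triphenylphosphonium bromide
Conditions: PPh3·HBr (1.05 equiv), MeOH, rt; crystallise
Reagents that add atoms: triphenylphosphine hydrobromide [Br-].[PH+](c1ccccc1)(c1ccccc1)c1ccccc1
Why: Acid ionises the doubly allylic tertiary alcohol to a pentadienyl cation and PPh3 attacks its unhindered terminus C11 (SN1′ allylic transposition), the standard way from vinyl carbinols to C15 Wittig salts; the saturated tertiary alcohols should not ionise at room temperature, and crystallisation should give the E isomer.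

Step 13
Reactants: 16 pseudoionone
Product: 17 (4E,6E)-3,7,11-trimethyldodeca-1,4,6,10-tetraen-3-ol (racemic)
Conditions: CH2=CHMgBr (1.2 equiv), THF, 0 °C; H2O
Reagents that add atoms: vinylmagnesium bromide C=C[Mg]Br
Why: Grignard 1,2-addition to the dienone carbonyl, the established first step from pseudoionone to acyclic C15 building blocks.

Step 14
Reactants: 17 (4E,6E)-3,7,11-trimethyldodeca-1,4,6,10-tetraen-3-ol
Product: 18 [(2E,4E,6E)-3,7,11-trimethyldodeca-2,4,6,10-tetraen-1-yl]triphenylphosphonium bromide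
Conditions: PPh3·HBr (1.05 equiv), MeOH, rt; crystallise
Reagents that add atoms: triphenylphosphine hydrobromide [Br-].[PH+](c1ccccc1)(c1ccccc1)c1ccccc1
Why: The same SN1′ phosphonium salt formation as in step 12, here on the hydrocarbon chain, with PPh3 attacking the primary terminus of the allylic cation.

Step 15
Reactants: 18 [(2E,4E,6E)-3,7,11-trimethyldodeca-2,4,6,10-tetraen-1-yl]triphenylphosphonium bromide; 19 (2E,4E,6E)-2,7-dimethylocta-2,4,6-trienedial
Product: 21 (2E,4E,6E,8E,10E,12E,14E)-2,7,11,15,19-pentamethylicosa-2,4,6,8,10,12,14,18-octaenal (12′-apo-ψ-caroten-12′-al), via acyclic C15 ylide 20 (not isolated)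
Conditions: 19 (3 equiv), NaOMe (1.0 equiv, slow addition), CH2Cl2/MeOH, 0 °C → rt; crystallise, recover 19
Reagents that add atoms: none
Why: Wittig reaction of the semi-stabilised allylic ylide with one formyl group of the dialdehyde, which is kept in excess so that the less electrophilic product aldehyde is not olefinated again; the isomer with an E bond at the new junction should crystallise.

Step 16
Reactants: 15 [(2E,4E)-5-[(1S,2R,5R)-2-hydroxy-5-(2-hydroxypropan-2-yl)-2-methylcyclopentyl]-3-methylpenta-2,4-dien-1-yl]triphenylphosphonium bromide; 21 12′-apo-ψ-caroten-12′-al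
Product: 24 (all-E)-(2R,5R,6S)-2,6-cyclolycopene-1,5-diol (target), via ring C15 ylide 22 (not isolated), via 11Z isomer 23 (not isolated)
Conditions: NaOMe (1.2 equiv), CH2Cl2/MeOH, 0 °C → rt; then EtOH, 78 °C, N2, dark; crystallise
Reagents that add atoms: none
Why: Wittig reaction builds C11=C12, and the hindered 11Z isomer that accompanies the E isomer should isomerise on heating as in other C15 + C25 carotenoid unions; the free tertiary alcohols tolerate methoxide and no stereocentre is touched.

**Compound list**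

1 | 5,6-dihydro-2H-pyran-2-one | O=C1C=CCCO1 | starting material
2 | isopropenylboronic acid pinacol ester | CC(=C)B1OC(C)(C)C(C)(C)O1 | starting material
3 | (4R)-4-(prop-1-en-2-yl)oxan-2-one | O=C1C[C@H](C(C)=C)CCO1 | intermediate
4 | ethyl (3R)-3-(2-hydroxyethyl)-4-methylpent-4-enoate | CCOC(=O)C[C@@H](CCO)C(C)=C | intermediate
5 | ethyl (3S)-3-(2-chloroethyl)-4-methylpent-4-enoate | CCOC(=O)C[C@@H](CCCl)C(C)=C | intermediate
6 | lithium enolate of 5 | CCOC(O[Li])=C[C@@H](CCCl)C(C)=C | intermediate
7 | ethyl (3R)-2-acetyl-3-(2-chloroethyl)-4-methylpent-4-enoate, both C2 epimers | CCOC(=O)C(C(C)=O)[C@@H](CCCl)C(C)=C | intermediate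
8 | ethyl (3R)-2-acetyl-3-(2-iodoethyl)-4-methylpent-4-enoate, both C2 epimers | CCOC(=O)C(C(C)=O)[C@@H](CCI)C(C)=C | intermediate
9 | ethyl (1S,2R,5R)-2-hydroxy-2-methyl-5-(prop-1-en-2-yl)cyclopentane-1-carboxylate | CCOC(=O)[C@H]1[C@H](C(C)=C)CC[C@@]1(C)O | intermediate
10 | ethyl (1S,2R,5R)-2-hydroxy-5-(2-hydroxypropan-2-yl)-2-methylcyclopentane-1-carboxylate | CCOC(=O)[C@H]1[C@H](C(C)(C)O)CC[C@@]1(C)O | intermediate
11 | (1R,2R,3R)-2-(hydroxymethyl)-3-(2-hydroxypropan-2-yl)-1-methylcyclopentan-1-ol | OC[C@H]1[C@H](C(C)(C)O)CC[C@@]1(C)O | intermediate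
12 | (1S,2R,5R)-2-hydroxy-5-(2-hydroxypropan-2-yl)-2-methylcyclopentane-1-carbaldehyde | O=C[C@H]1[C@H](C(C)(C)O)CC[C@@]1(C)O | intermediate
13 | (3E)-4-[(1S,2R,5R)-2-hydroxy-5-(2-hydroxypropan-2-yl)-2-methylcyclopentyl]but-3-en-2-one | CC(=O)/C=C/[C@H]1[C@H](C(C)(C)O)CC[C@@]1(C)O | intermediate
14 | (1R,2S,3R)-2-[(1E)-3-hydroxy-3-methylpenta-1,4-dien-1-yl]-3-(2-hydroxypropan-2-yl)-1-methylcyclopentan-1-ol, carbinol epimers | C=CC(C)(O)/C=C/[C@H]1[C@H](C(C)(C)O)CC[C@@]1(C)O | intermediate
15 | [(2E,4E)-5-[(1S,2R,5R)-2-hydroxy-5-(2-hydroxypropan-2-yl)-2-methylcyclopentyl]-3-methylpenta-2,4-dien-1-yl]triphenylphosphonium bromide | c1ccccc1[P+](c1ccccc1)(c1ccccc1)C/C=C(C)/C=C/[C@H]1[C@H](C(C)(C)O)CC[C@@]1(C)O.[Br-] | intermediate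
16 | pseudoionone, (3E,5E)-6,10-dimethylundeca-3,5,9-trien-2-one | CC(C)=CCC/C(C)=C/C=C/C(C)=O | starting material
17 | (4E,6E)-3,7,11-trimethyldodeca-1,4,6,10-tetraen-3-ol, racemic | CC(C)=CCC/C(C)=C/C=C/C(C)(O)C=C | intermediate
18 | [(2E,4E,6E)-3,7,11-trimethyldodeca-2,4,6,10-tetraen-1-yl]triphenylphosphonium bromide | CC(C)=CCC/C(C)=C/C=C/C(C)=C/C[P+](c1ccccc1)(c1ccccc1)c1ccccc1.[Br-] | intermediate
19 | (2E,4E,6E)-2,7-dimethylocta-2,4,6-trienedial | O=C/C(C)=C/C=C/C=C(C)/C=O | starting material
20 | ylide of 18, triphenyl[(2E,4E,6E)-3,7,11-trimethyldodeca-2,4,6,10-tetraen-1-ylidene]phosphorane | CC(C)=CCC/C(C)=C/C=C/C(C)=C/C=P(c1ccccc1)(c1ccccc1)c1ccccc1 | intermediate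
21 | (2E,4E,6E,8E,10E,12E,14E)-2,7,11,15,19-pentamethylicosa-2,4,6,8,10,12,14,18-octaenal | CC(C)=CCC/C(C)=C/C=C/C(C)=C/C=C/C(C)=C/C=C/C=C(C)/C=O | intermediate
22 | ylide of 15, [(2E,4E)-5-[(1S,2R,5R)-2-hydroxy-5-(2-hydroxypropan-2-yl)-2-methylcyclopentyl]-3-methylpenta-2,4-dien-1-ylidene]triphenylphosphorane | c1ccccc1P(c1ccccc1)(c1ccccc1)=C/C=C(C)/C=C/[C@H]1[C@H](C(C)(C)O)CC[C@@]1(C)O | intermediate
23 | (11Z)-(2R,5R,6S)-2,6-cyclolycopene-1,5-diol | CC(C)=CCC/C(C)=C/C=C/C(C)=C/C=C/C(C)=C/C=C/C=C(C)/C=C\C=C(C)\C=C\[C@H]1[C@H](C(C)(C)O)CC[C@@]1(C)O | intermediate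
24 | (all-E)-(2R,5R,6S)-2,6-cyclolycopene-1,5-diol; (1R,2S,3R)-3-(2-hydroxypropan-2-yl)-1-methyl-2-[(1E,3E,5E,7E,9E,11E,13E,15E,17E,19E)-3,7,12,16,20,24-hexamethylpentacosa-1,3,5,7,9,11,13,15,17,19,23-undecaen-1-yl]cyclopentan-1-ol | CC(C)=CCC/C(C)=C/C=C/C(C)=C/C=C/C(C)=C/C=C/C=C(C)/C=C/C=C(C)/C=C/[C@H]1[C@H](C(C)(C)O)CC[C@@]1(C)O | target

**Step count**

Total: 16 steps. Longest linear sequence: 13 steps (steps 1–12 and 16); steps 13–15 form the C25 aldehyde in parallel.

**Steps most likely to fail**

Step 6. Enolisation at C6 may be slower than ring closure, so that both epimers of 8 cyclise and two cis-hydroxy esters form; part of the substrate may also be held back as its samarium enolate. The fallback fixes C6 before the closure with an oxazolidinone auxiliary and keeps the same C4–C5 Barbier closure. It sets out from 5. Saponification (LiOH, THF/H2O, 0 °C) should give (3S)-3-(2-chloroethyl)-4-methylpent-4-enoic acid F1. The mixed pivalic anhydride and lithiated (4R)-4-benzyl-1,3-oxazolidin-2-one should then give (4R)-4-benzyl-3-[(3S)-3-(2-chloroethyl)-4-methylpent-4-enoyl]-1,3-oxazolidin-2-one F2. Enolisation with LiN(i-Pr)2 and acylation with acetyl chloride at −78 °C, on the enolate face away from the benzyl group, should give (4R)-3-[(2S,3R)-2-acetyl-3-(2-chloroethyl)-4-methylpent-4-enoyl]-4-benzyl-1,3-oxazolidin-2-one F3, a β-keto imide whose C6 does not epimerise. NaI in acetone should give the iodide (4R)-3-[(2S,3R)-2-acetyl-3-(2-iodoethyl)-4-methylpent-4-enoyl]-4-benzyl-1,3-oxazolidin-2-one F4. SmI2 closure under the conditions of step 6 should give (4R)-4-benzyl-3-{[(1S,2R,5R)-2-hydroxy-2-methyl-5-(prop-1-en-2-yl)cyclopentyl]carbonyl}-1,3-oxazolidin-2-one F5. LiBH4 should release (1R,2R,3R)-2-(hydroxymethyl)-1-methyl-3-(prop-1-en-2-yl)cyclopentan-1-ol F6, and Mukaiyama hydration as in step 7 returns the route at 11.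

Step 9. The free β-hydroxy aldehyde may cleave by retro-aldol reaction, dehydrate or be over-oxidised during its formation and the olefination that follows. The fallback masks both tertiary alcohols and sets out from 10. Et3SiOTf/2,6-lutidine should give ethyl (1S,2R,5R)-2-methyl-2-[(triethylsilyl)oxy]-5-{2-[(triethylsilyl)oxy]propan-2-yl}cyclopentane-1-carboxylate F7. i-Bu2AlH at −78 °C should give the aldehyde (1S,2R,5R)-2-methyl-2-[(triethylsilyl)oxy]-5-{2-[(triethylsilyl)oxy]propan-2-yl}cyclopentane-1-carbaldehyde F8, which cannot undergo retro-aldol cleavage. The olefination of step 10 should give (3E)-4-[(1S,2R,5R)-2-methyl-2-[(triethylsilyl)oxy]-5-{2-[(triethylsilyl)oxy]propan-2-yl}cyclopentyl]but-3-en-2-one F9, and HF·pyridine in THF returns the route at 13.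

Step 12. Acid ionisation may be followed by fragmentation of the ring bond C5–C6 from the cationic character at C7, by dehydration of the C5 alcohol or by poor E/Z control. The fallback avoids any cation and sets out from 12. Wittig reaction with [(2E)-4-ethoxy-2-methyl-4-oxobut-2-en-1-yl]triphenylphosphonium bromide and 1,2-epoxybutane as neutral base, then iodine-catalysed equilibration, should give ethyl (2E,4E)-5-[(1S,2R,5R)-2-hydroxy-5-(2-hydroxypropan-2-yl)-2-methylcyclopentyl]-3-methylpenta-2,4-dienoate F10. i-Bu2AlH should give (2E,4E)-5-[(1S,2R,5R)-2-hydroxy-5-(2-hydroxypropan-2-yl)-2-methylcyclopentyl]-3-methylpenta-2,4-dien-1-ol F11. CBr4/PPh3 at 0 °C should convert only the primary allylic alcohol, giving (1R,2S,3R)-2-[(1E,3E)-5-bromo-3-methylpenta-1,3-dien-1-yl]-3-(2-hydroxypropan-2-yl)-1-methylcyclopentan-1-ol F12, and PPh3 returns the route at 15.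

**Further compounds**

F1 | step 6 | (3S)-3-(2-chloroethyl)-4-methylpent-4-enoic acid | OC(=O)C[C@@H](CCCl)C(C)=C
F2 | step 6 | (4R)-4-benzyl-3-[(3S)-3-(2-chloroethyl)-4-methylpent-4-enoyl]-1,3-oxazolidin-2-one | O=C(C[C@@H](CCCl)C(C)=C)N1[C@H](Cc2ccccc2)COC1=O
F3 | step 6 | (4R)-3-[(2S,3R)-2-acetyl-3-(2-chloroethyl)-4-methylpent-4-enoyl]-4-benzyl-1,3-oxazolidin-2-one | CC(=O)[C@@H](C(=O)N1[C@H](Cc2ccccc2)COC1=O)[C@@H](CCCl)C(C)=C
F4 | step 6 | (4R)-3-[(2S,3R)-2-acetyl-3-(2-iodoethyl)-4-methylpent-4-enoyl]-4-benzyl-1,3-oxazolidin-2-one | CC(=O)[C@@H](C(=O)N1[C@H](Cc2ccccc2)COC1=O)[C@@H](CCI)C(C)=C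
F5 | step 6 | (4R)-4-benzyl-3-{[(1S,2R,5R)-2-hydroxy-2-methyl-5-(prop-1-en-2-yl)cyclopentyl]carbonyl}-1,3-oxazolidin-2-one | O=C([C@H]1[C@H](C(C)=C)CC[C@@]1(C)O)N1[C@H](Cc2ccccc2)COC1=O
F6 | step 6 | (1R,2R,3R)-2-(hydroxymethyl)-1-methyl-3-(prop-1-en-2-yl)cyclopentan-1-ol | OC[C@H]1[C@H](C(C)=C)CC[C@@]1(C)O
F7 | step 9 | ethyl (1S,2R,5R)-2-methyl-2-[(triethylsilyl)oxy]-5-{2-[(triethylsilyl)oxy]propan-2-yl}cyclopentane-1-carboxylate | CCOC(=O)[C@H]1[C@H](C(C)(C)O[Si](CC)(CC)CC)CC[C@@]1(C)O[Si](CC)(CC)CC
F8 | step 9 | (1S,2R,5R)-2-methyl-2-[(triethylsilyl)oxy]-5-{2-[(triethylsilyl)oxy]propan-2-yl}cyclopentane-1-carbaldehyde | O=C[C@H]1[C@H](C(C)(C)O[Si](CC)(CC)CC)CC[C@@]1(C)O[Si](CC)(CC)CC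
F9 | step 9 | (3E)-4-[(1S,2R,5R)-2-methyl-2-[(triethylsilyl)oxy]-5-{2-[(triethylsilyl)oxy]propan-2-yl}cyclopentyl]but-3-en-2-one | CC(=O)/C=C/[C@H]1[C@H](C(C)(C)O[Si](CC)(CC)CC)CC[C@@]1(C)O[Si](CC)(CC)CC
F10 | step 12 | ethyl (2E,4E)-5-[(1S,2R,5R)-2-hydroxy-5-(2-hydroxypropan-2-yl)-2-methylcyclopentyl]-3-methylpenta-2,4-dienoate | CCOC(=O)/C=C(C)/C=C/[C@H]1[C@H](C(C)(C)O)CC[C@@]1(C)O
F11 | step 12 | (2E,4E)-5-[(1S,2R,5R)-2-hydroxy-5-(2-hydroxypropan-2-yl)-2-methylcyclopentyl]-3-methylpenta-2,4-dien-1-ol | OC/C=C(C)/C=C/[C@H]1[C@H](C(C)(C)O)CC[C@@]1(C)O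
F12 | step 12 | (1R,2S,3R)-2-[(1E,3E)-5-bromo-3-methylpenta-1,3-dien-1-yl]-3-(2-hydroxypropan-2-yl)-1-methylcyclopentan-1-ol | BrC/C=C(C)/C=C/[C@H]1[C@H](C(C)(C)O)CC[C@@]1(C)O
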